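**Retrosynthetic overview**

1. Feature: C5, C6, C7 and C8 of ring A are four adjacent oxygen-bearing carbons, which are the four ring carbons of a squaric ester, and C4a=C8a is the free C5=C6 double bond of a 2-aryl-3-methoxy-4-pyranone (ring C).
2. End game: 16 from flavone 14 by methylation of the chelated 5-OH and hydrogenolysis of both benzyl ethers.
3. Key disconnection: C5–C4a of 14, leading back to the 4-(pyranon-2-yl)-4-methoxycyclobutenone 11 (thermal 4π opening, then 6π closure builds ring A).
4. 11 from dimethyl squarate 6 and the 6-lithiated pyranone 5 (C8–C8a bond), alkoxide O-methylation, and a methoxy-to-benzyloxy swap at the vinylogous ester carbon (future C7). 5 from pyromeconic acid 1 by C2 iodination, O-methylation and Suzuki coupling with 4.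
5. Ring order: ring C is purchased, ring B is attached by cross-coupling, ring A is formed last.

Key step: step 6

Assumption: 9, 11 and 13 each carry one sp3 stereocentre and are handled as racemates; this centre is lost on aromatisation in step 6, so the achiral target needs no stereocontrol. Cyclobutenones 9 and 11 should be kept below about 40 °C until step 6.

**Step 1**
Reactants: 1 3-hydroxy-4H-pyran-4-one
Product: 2 3-hydroxy-2-iodo-4H-pyran-4-one
Conditions: NIS (1.05 equiv), MeCN, 0 °C → rt, dark
Reagents that add atoms: N-iodosuccinimide, O=C1CCC(=O)N1I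
Why: The 3-hydroxyl makes C2 (ortho to it and next to the ring oxygen) the nucleophilic enol carbon of the pyranone, so electrophilic iodination with NIS, a phenol-type halogenation, should occur there only.

**Step 2**
Reactants: 2 3-hydroxy-2-iodo-4H-pyran-4-one
Product: 3 2-iodo-3-methoxy-4H-pyran-4-one
Conditions: MeI, K2CO3, acetone, 40 °C
Reagents that add atoms: iodomethane, CI
Why: Williamson O-methylation of the acidic enolic hydroxyl under mild carbonate conditions, which should leave the vinylogous acyl iodide untouched.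

**Step 3**
Reactants: 3 2-iodo-3-methoxy-4H-pyran-4-one; 4 4-(benzyloxy)phenylboronic acid
Product: 5 2-[4-(benzyloxy)phenyl]-3-methoxy-4H-pyran-4-one
Conditions: Pd(PPh3)4 (5 mol %), K3PO4, 1,4-dioxane/H2O, 80 °C
Reagents that add atoms: none
Why: Suzuki–Miyaura coupling: the C2–I bond is a vinylogous acyl iodide that adds readily to zerovalent palladium, and the boronic acid delivers ring B with its benzyl ether already in place.

**Step 4**
Reactants: 5 2-[4-(benzyloxy)phenyl]-3-methoxy-4H-pyran-4-one; 6 dimethyl squarate
Product: 9 racemic 4-{6-[4-(benzyloxy)phenyl]-5-methoxy-4-oxo-4H-pyran-2-yl}-2,3,4-trimethoxycyclobut-2-en-1-one, via 6-lithiopyranone 7 (not isolated), via lithium alkoxide 8 (not isolated)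
Conditions: LiTMP (lithium 2,2,6,6-tetramethylpiperidide, 1.1 equiv), THF, −78 °C, 10 min; cannulate into 6 (1.2 equiv), THF, −78 °C; MeOTf (1.5 equiv), −78 → −20 °C; aq. NaHCO3
Reagents that add atoms: methyl trifluoromethanesulfonate, COS(=O)(=O)C(F)(F)F
Why: Directed C–H lithiation with the hindered amide removes the most acidic ring proton (C6–H, alpha to the ring oxygen, as at C2 of chromones), the organolithium adds 1,2 to one of the two equivalent squarate carbonyls at −78 °C as aryl- and alkenyllithiums are known to do, and the lithium alkoxide is O-methylated in the same flask by methyl triflate; the new quaternary centre forms without control, so 9 is racemic.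

**Step 5**
Reactants: 9 racemic 4-{6-[4-(benzyloxy)phenyl]-5-methoxy-4-oxo-4H-pyran-2-yl}-2,3,4-trimethoxycyclobut-2-en-1-one; 10 benzyl alcohol
Product: 11 racemic 3-(benzyloxy)-4-{6-[4-(benzyloxy)phenyl]-5-methoxy-4-oxo-4H-pyran-2-yl}-2,4-dimethoxycyclobut-2-en-1-one
Conditions: 10 (5 equiv), NaH (0.2 equiv), 4 Å MS, THF, 0 °C
Reagents that add atoms: none
Why: Vinylogous transesterification by conjugate addition–elimination: benzyloxide adds to C3, the only alkoxy-bearing carbon beta to the cyclobutenone carbonyl, and methoxide leaves, with the sieves taking up methanol to drive the equilibrium, while the methoxy groups on C2, on C4 and on the pyranone have no such pathway and the stereocentre is untouched.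

**Step 6**
Reactants: 11 racemic 3-(benzyloxy)-4-{6-[4-(benzyloxy)phenyl]-5-methoxy-4-oxo-4H-pyran-2-yl}-2,4-dimethoxycyclobut-2-en-1-one
Product: 14 7-(benzyloxy)-2-[4-(benzyloxy)phenyl]-5-hydroxy-3,6,8-trimethoxy-4H-chromen-4-one, via dienylketene 12 (not isolated), via keto tautomer 13 (not isolated)
Conditions: degassed p-xylene (0.02 M), 130 °C, Ar
Reagents that add atoms: none
Why: Heating should open the cyclobutenone by conrotatory 4π electrocyclic cleavage of the bond between the carbonyl carbon and the quaternary carbon, giving dienylketene 12, in which the lone-pair-donating methoxy group on the former quaternary carbon has rotated outward and the pyranonyl group therefore lies on the same side as the ketene. A thermal disrotatory 6π electrocyclisation over the ketene C=C, the central C=C and the pyranone C5=C6 bond then joins the electrophilic ketene carbon to the nucleophilic alpha-carbon of the pyranone, forming C5–C4a and closing ring A as cyclohexadienone 13, which enolises to the hydrogen-bonded 5-phenol 14 and restores the pyranone conjugation. The closest known reaction type is the Moore rearrangement of 4-aryl-, 4-heteroaryl- and 4-alkenyl-4-alkoxycyclobutenones to monoprotected hydroquinones and phenols, with the enol-ether-type double bond of the pyranone taking the place of the aryl or alkenyl π bond. No stereocentre persists, since the racemic sp3 carbon of 11 becomes aromatic C8 and the transient sp3 C4a of 13 is lost on enolisation. The step needs inward rotation of the pyranonyl group and an unchanged sequence of oxygens: the first follows from the outward preference of the methoxy donor, the second from the in-order transfer of the four cyclobutenone carbons onto C5 (OH), C6 (OMe), C7 (OBn) and C8 (OMe), and the methyl ether on the quaternary carbon leaves no hydroxyl that could intercept the ketene.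

**Step 7**
Reactants: 14 7-(benzyloxy)-2-[4-(benzyloxy)phenyl]-5-hydroxy-3,6,8-trimethoxy-4H-chromen-4-one
Product: 15 7-(benzyloxy)-2-[4-(benzyloxy)phenyl]-3,5,6,8-tetramethoxy-4H-chromen-4-one
Conditions: MeI (5 equiv), K2CO3, DMF, 50 °C
Reagents that add atoms: iodomethane, CI
Why: Williamson methylation; the 5-hydroxyl is hydrogen-bonded to the C4 carbonyl and flanked by the 6-methoxy group, so excess iodomethane in warm DMF is used, conditions the benzyl ethers should tolerate.

**Step 8**
Reactants: 15 7-(benzyloxy)-2-[4-(benzyloxy)phenyl]-3,5,6,8-tetramethoxy-4H-chromen-4-one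
Product: 16 7-hydroxy-2-(4-hydroxyphenyl)-3,5,6,8-tetramethoxy-4H-chromen-4-one
Conditions: H2 (1 atm), palladium on carbon (10% Pd/C), EtOAc/MeOH, rt
Reagents that add atoms: none
Why: Catalytic hydrogenolysis should cleave both aryl benzyl ethers at 1 atm, while the tetrasubstituted C2=C3 bond and the carbonyl of the flavone are not reduced under these mild conditions.

**Compound list**

1 | 3-hydroxy-4H-pyran-4-one (pyromeconic acid) | Oc1coccc1=O | starting material
2 | 3-hydroxy-2-iodo-4H-pyran-4-one | Oc1c(I)occc1=O | intermediate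
3 | 2-iodo-3-methoxy-4H-pyran-4-one | COc1c(I)occc1=O | intermediate
4 | 4-(benzyloxy)phenylboronic acid | OB(O)c1ccc(OCc2ccccc2)cc1 | starting material
5 | 2-[4-(benzyloxy)phenyl]-3-methoxy-4H-pyran-4-one | COc1c(-c2ccc(OCc3ccccc3)cc2)occc1=O | intermediate
6 | dimethyl squarate (3,4-dimethoxycyclobut-3-ene-1,2-dione) | COC1=C(OC)C(=O)C1=O | starting material
7 | {6-[4-(benzyloxy)phenyl]-5-methoxy-4-oxo-4H-pyran-2-yl}lithium | [Li]c1cc(=O)c(OC)c(-c2ccc(OCc3ccccc3)cc2)o1 | intermediate
8 | racemic lithium 1-{6-[4-(benzyloxy)phenyl]-5-methoxy-4-oxo-4H-pyran-2-yl}-2,3-dimethoxy-4-oxocyclobut-2-en-1-olate | [Li+].[O-]C1(c2cc(=O)c(OC)c(-c3ccc(OCc4ccccc4)cc3)o2)C(OC)=C(OC)C1=O | intermediate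
9 | racemic 4-{6-[4-(benzyloxy)phenyl]-5-methoxy-4-oxo-4H-pyran-2-yl}-2,3,4-trimethoxycyclobut-2-en-1-one | O=C1C(OC)=C(OC)C1(OC)c1cc(=O)c(OC)c(-c2ccc(OCc3ccccc3)cc2)o1 | intermediate
10 | benzyl alcohol | OCc1ccccc1 | starting material
11 | racemic 3-(benzyloxy)-4-{6-[4-(benzyloxy)phenyl]-5-methoxy-4-oxo-4H-pyran-2-yl}-2,4-dimethoxycyclobut-2-en-1-one | O=C1C(OC)=C(OCc2ccccc2)C1(OC)c1cc(=O)c(OC)c(-c2ccc(OCc3ccccc3)cc2)o1 | intermediate
12 | (3Z)-3-(benzyloxy)-4-{6-[4-(benzyloxy)phenyl]-5-methoxy-4-oxo-4H-pyran-2-yl}-2,4-dimethoxybuta-1,3-dien-1-one (pyranonyl group cis to the ketene carbon) | O=C=C(OC)/C(OCc1ccccc1)=C(/OC)c1cc(=O)c(OC)c(-c2ccc(OCc3ccccc3)cc2)o1 | intermediate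
13 | racemic 7-(benzyloxy)-2-[4-(benzyloxy)phenyl]-3,6,8-trimethoxy-4H-chromene-4,5(4aH)-dione | O=C1C(OC)=C(OCc2ccccc2)C(OC)=C2OC(-c3ccc(OCc4ccccc4)cc3)=C(OC)C(=O)C12 | intermediate
14 | 7-(benzyloxy)-2-[4-(benzyloxy)phenyl]-5-hydroxy-3,6,8-trimethoxy-4H-chromen-4-one | COc1c(OCc2ccccc2)c(OC)c2oc(-c3ccc(OCc4ccccc4)cc3)c(OC)c(=O)c2c1O | intermediate
15 | 7-(benzyloxy)-2-[4-(benzyloxy)phenyl]-3,5,6,8-tetramethoxy-4H-chromen-4-one | COc1c(OCc2ccccc2)c(OC)c2oc(-c3ccc(OCc4ccccc4)cc3)c(OC)c(=O)c2c1OC | intermediate
16 | 7-hydroxy-2-(4-hydroxyphenyl)-3,5,6,8-tetramethoxy-4H-chromen-4-one | COc1c(O)c(OC)c2oc(-c3ccc(O)cc3)c(OC)c(=O)c2c1OC | target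

**Total step count:** 8
**Longest linear sequence:** 8 steps (1 → 16)

**Steps most likely to fail**

Step 6. The ring opening is reversible, and dienylketene 12 may oligomerise or decompose faster than it closes onto the cross-conjugated pyranone double bond, so that ring A does not form. The fallback forms ring A first on a plain alkene and closes ring C afterwards; it sets out from 6 and comes back at 15, so step 7 is not needed. 1-Methoxyvinyllithium (methyl vinyl ether, t-BuLi, THF) would be added to 6 at −78 °C with MeOTf quench to give racemic 2,3,4-trimethoxy-4-(1-methoxyethenyl)cyclobut-2-en-1-one F1. The alkoxy exchange of step 5 with 10 would give racemic 3-(benzyloxy)-2,4-dimethoxy-4-(1-methoxyethenyl)cyclobut-2-en-1-one F2. Thermolysis in toluene at 110 °C, the well-established ring expansion of 4-alkenylcyclobutenones, should give 3-(benzyloxy)-2,4,5-trimethoxyphenol F3, whose single free ring position is ortho to the hydroxyl. Hoesch acylation at that position with methoxyacetonitrile (ZnCl2, HCl, Et2O, then aqueous hydrolysis) would give 1-[4-(benzyloxy)-2-hydroxy-3,5,6-trimethoxyphenyl]-2-methoxyethan-1-one F4. An Allan–Robinson condensation of F4 with 4-(benzyloxy)benzoic anhydride and potassium 4-(benzyloxy)benzoate at about 175 °C would close ring C and give 15.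

Step 4. The 6-lithiated pyranone 7 may self-condense or fragment before capture, metalation may occur in part at C5 or at the benzylic CH2, the organolithium may attack the vinylogous ester carbon of 6 instead of the carbonyl, and methyl triflate may alkylate the pyranone carbonyl oxygen. The fallback generates the nucleophile by halogen–magnesium exchange in place of deprotonation; it sets out from 5 and comes back at 9. Zincation of 5 with TMPZnCl·LiCl in THF at 25 °C, a mild amide base that metalates chromone-type CH next to the ring oxygen, followed by iodine quench would give 2-[4-(benzyloxy)phenyl]-6-iodo-3-methoxy-4H-pyran-4-one F5. Iodine–magnesium exchange with iPrMgCl·LiCl at −78 °C, addition of 6 and aqueous NH4Cl work-up would give racemic 4-{6-[4-(benzyloxy)phenyl]-5-methoxy-4-oxo-4H-pyran-2-yl}-4-hydroxy-2,3-dimethoxycyclobut-2-en-1-one F6. O-Methylation of F6 with MeI, Ag2O and K2CO3 in MeCN at rt would give 9.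

Step 5. Benzyloxide may add to the cyclobutenone carbonyl and cleave the strained ring, or the exchange may stall short of completion. The fallback makes the swap in two stages without alkoxide; it sets out from 9 and comes back at 11. Dilute aqueous HCl in THF at 20 °C, the standard hydrolysis of 3-alkoxycyclobutenones to cyclobutane-1,3-diones, would give racemic 4-{6-[4-(benzyloxy)phenyl]-5-methoxy-4-oxo-4H-pyran-2-yl}-3-hydroxy-2,4-dimethoxycyclobut-2-en-1-one F7. In F7 the two oxygens flanking C2 are enantiotopic, so Mitsunobu O-benzylation with 10 (PPh3, DIAD, THF, 0 °C) can give only racemic 11.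

**Further compounds**

F1 | step 6 | racemic 2,3,4-trimethoxy-4-(1-methoxyethenyl)cyclobut-2-en-1-one | C=C(OC)C1(OC)C(OC)=C(OC)C1=O
F2 | step 6 | racemic 3-(benzyloxy)-2,4-dimethoxy-4-(1-methoxyethenyl)cyclobut-2-en-1-one | C=C(OC)C1(OC)C(OCc2ccccc2)=C(OC)C1=O
F3 | step 6 | 3-(benzyloxy)-2,4,5-trimethoxyphenol | COc1cc(O)c(OC)c(OCc2ccccc2)c1OC
F4 | step 6 | 1-[4-(benzyloxy)-2-hydroxy-3,5,6-trimethoxyphenyl]-2-methoxyethan-1-one | COCC(=O)c1c(O)c(OC)c(OCc2ccccc2)c(OC)c1OC
F5 | step 4 | 2-[4-(benzyloxy)phenyl]-6-iodo-3-methoxy-4H-pyran-4-one | Ic1cc(=O)c(OC)c(-c2ccc(OCc3ccccc3)cc2)o1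
F6 | step 4 | racemic 4-{6-[4-(benzyloxy)phenyl]-5-methoxy-4-oxo-4H-pyran-2-yl}-4-hydroxy-2,3-dimethoxycyclobut-2-en-1-one | O=C1C(OC)=C(OC)C1(O)c1cc(=O)c(OC)c(-c2ccc(OCc3ccccc3)cc2)o1
F7 | step 5 | racemic 4-{6-[4-(benzyloxy)phenyl]-5-methoxy-4-oxo-4H-pyran-2-yl}-3-hydroxy-2,4-dimethoxycyclobut-2-en-1-one | O=C1C(OC)=C(O)C1(OC)c1cc(=O)c(OC)c(-c2ccc(OCc3ccccc3)cc2)o1
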